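**Retrosynthetic overview**
- The γ-lactone is the only ring made and is closed last. It is opened to an ortho-bromo benzylic N,N-diisopropylcarbamate, whose carbamate C=O becomes the lactone carbonyl (Br–Li exchange, O→C carbamoyl shift, acid lactonisation).
- The aryl bromide comes from regioselective bromination of the (S)-1-(3,5-dimethoxyphenyl)alkyl carbamate.
- Key disconnection C3–C3a: a nucleophilic carbinol carbon (α-oxy carbanion from the O-alkyl carbamate, s-BuLi/(+)-sparteine, then Zn) is cross-coupled with 1-bromo-3,5-dimethoxybenzene. This step sets C3.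
- The C15 chain comes from the Grignard reagent of 12-bromododecyl carbamate and (S)-propylene oxide, which supplies the side-chain carbinol stereocentre; the alkoxide is silylated in the same flask.

Assumption: a one-pot sequence without isolation counts as one step; (+)-sparteine and the numbered starting materials are taken as commercially available.

**Step 1**
Reactants: 1 12-bromododecan-1-ol; 2 N,N-diisopropylcarbamoyl chloride
Product: 3 12-bromododecyl N,N-diisopropylcarbamate
Conditions: 2 (1.2 equiv), i-Pr2NEt (1.5 equiv), DMAP (0.1 equiv), CH2Cl2, reflux, 24–48 h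
Reagents that add atoms: none
Why: O-carbamoylation (nucleophilic acyl substitution) of the primary alcohol with a non-nucleophilic base that spares the alkyl bromide; the hindered carbamate later directs the lithiation and supplies the lactone carbonyl.

**Step 2**
Reactants: 3 12-bromododecyl N,N-diisopropylcarbamate; 4 (S)-2-methyloxirane
Product: 7 (S)-14-[(tert-butyldimethylsilyl)oxy]pentadecyl N,N-diisopropylcarbamate, via Grignard reagent 5 (not isolated), via bromomagnesium alkoxide 6 (not isolated)
Conditions: Mg, cat. I2, THF, 45 °C; CuI (10 mol%), 4 (1.3 equiv), −30 → 0 °C; then TBSCl, imidazole, DMF, rt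
Reagents that add atoms: tert-butyldimethylsilyl chloride (TBSCl), CC(C)(C)[Si](C)(C)Cl
Why: The hindered diisopropylcarbamate tolerates Grignard formation, and Cu(I)-catalysed SN2 epoxide opening at the unsubstituted carbon leaves the epoxide C–O stereocentre untouched, so the (S)-carbinol comes directly from (S)-propylene oxide and its alkoxide is silylated in situ.

**Step 3**
Reactants: 7 (S)-14-[(tert-butyldimethylsilyl)oxy]pentadecyl N,N-diisopropylcarbamate; 8 1-bromo-3,5-dimethoxybenzene
Product: 11 (1S,14S)-14-[(tert-butyldimethylsilyl)oxy]-1-(3,5-dimethoxyphenyl)pentadecyl N,N-diisopropylcarbamate, via lithiated carbamate 9 (not isolated), via alkylzinc chloride 10 (not isolated)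
Conditions: s-BuLi (1.3 equiv), (+)-sparteine (1.3 equiv), Et2O, −78 °C, 5 h; ZnCl2 (THF), −78 °C → rt; 8 (1.2 equiv), Pd2(dba)3 (2.5 mol%), t-Bu3P·HBF4 (6 mol%), rt → 40 °C
Reagents that add atoms: none
Why: Hoppe asymmetric deprotonation with s-BuLi/(+)-sparteine removes the pro-R hydrogen to give a configurationally stable, dipole-stabilised α-oxy carbanion, and Li→Zn transmetalation and Negishi coupling (the lithiation/zincation/arylation sequence known for N-Boc-pyrrolidine and O-alkyl carbamates) proceed with retention, so the aryl group replaces the pro-R hydrogen and sets (1S) (expected er about 97:3, seen as dr), with t-Bu3P suppressing β-hydride elimination.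

**Step 4**
Reactants: 11 (1S,14S)-14-[(tert-butyldimethylsilyl)oxy]-1-(3,5-dimethoxyphenyl)pentadecyl N,N-diisopropylcarbamate
Product: 12 (1S,14S)-1-(2-bromo-3,5-dimethoxyphenyl)-14-[(tert-butyldimethylsilyl)oxy]pentadecyl N,N-diisopropylcarbamate
Conditions: NBS (1.05 equiv), NaHCO3, MeCN, 0 °C → rt, dark
Reagents that add atoms: N-bromosuccinimide (NBS), O=C1CCC(=O)N1Br
Why: Electrophilic aromatic bromination goes to the position para to one OMe and ortho to the other (C2), as is usual for 3,5-dimethoxybenzyl systems, in preference to the position between the two OMe groups; the buffered ionic conditions leave the TBS ether, carbamate and both stereocentres untouched.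

**Step 5**
Reactants: 12 (1S,14S)-1-(2-bromo-3,5-dimethoxyphenyl)-14-[(tert-butyldimethylsilyl)oxy]pentadecyl N,N-diisopropylcarbamate
Product: 15 (3S)-3-[(13S)-13-hydroxytetradecyl]-5,7-dimethoxy-2-benzofuran-1(3H)-one, via aryllithium 13 (not isolated), via lithium alkoxide amide 14 (not isolated)
Conditions: t-BuLi (2.1 equiv), THF, −78 → 0 °C; then 3 M aq. HCl, 60 °C
Reagents that add atoms: none
Why: Br–Li exchange triggers the anionic homo-Fries rearrangement (1,4 O→C carbamoyl shift through a five-membered tetrahedral intermediate) to the ortho-(α-hydroxyalkyl)benzamide, and acid then drives N→O acyl transfer (lactonisation with loss of i-Pr2NH) and cleaves the TBS ether; the benzylic C–O bond is never broken, so (3S) is retained.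

**Compound list**
1 | 12-bromododecan-1-ol | OCCCCCCCCCCCCBr | starting material
2 | N,N-diisopropylcarbamoyl chloride | CC(C)N(C(C)C)C(Cl)=O | starting material
3 | 12-bromododecyl N,N-diisopropylcarbamate | BrCCCCCCCCCCCCOC(=O)N(C(C)C)C(C)C | intermediate
4 | (S)-2-methyloxirane [(S)-propylene oxide] | C[C@H]1CO1 | starting material
5 | [12-(diisopropylcarbamoyloxy)dodecyl]magnesium bromide | Br[Mg]CCCCCCCCCCCCOC(=O)N(C(C)C)C(C)C | intermediate
6 | bromomagnesium alkoxide of (S)-14-hydroxypentadecyl N,N-diisopropylcarbamate | C[C@H](O[Mg]Br)CCCCCCCCCCCCCOC(=O)N(C(C)C)C(C)C | intermediate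
7 | (S)-14-[(tert-butyldimethylsilyl)oxy]pentadecyl N,N-diisopropylcarbamate | C[C@H](O[Si](C)(C)C(C)(C)C)CCCCCCCCCCCCCOC(=O)N(C(C)C)C(C)C | intermediate
8 | 1-bromo-3,5-dimethoxybenzene | COc1cc(Br)cc(OC)c1 | starting material
9 | (1R,14S)-14-[(tert-butyldimethylsilyl)oxy]-1-lithiopentadecyl N,N-diisopropylcarbamate, (+)-sparteine complex | C[C@H](O[Si](C)(C)C(C)(C)C)CCCCCCCCCCCC[C@@H]([Li])OC(=O)N(C(C)C)C(C)C | intermediate
10 | (1R,14S)-14-[(tert-butyldimethylsilyl)oxy]-1-(chlorozincio)pentadecyl N,N-diisopropylcarbamate | C[C@H](O[Si](C)(C)C(C)(C)C)CCCCCCCCCCCC[C@@H]([Zn]Cl)OC(=O)N(C(C)C)C(C)C | intermediate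
11 | (1S,14S)-14-[(tert-butyldimethylsilyl)oxy]-1-(3,5-dimethoxyphenyl)pentadecyl N,N-diisopropylcarbamate | COc1cc(OC)cc(c1)[C@H](CCCCCCCCCCCC[C@H](C)O[Si](C)(C)C(C)(C)C)OC(=O)N(C(C)C)C(C)C | intermediate
12 | (1S,14S)-1-(2-bromo-3,5-dimethoxyphenyl)-14-[(tert-butyldimethylsilyl)oxy]pentadecyl N,N-diisopropylcarbamate | COc1cc(OC)c(Br)c(c1)[C@H](CCCCCCCCCCCC[C@H](C)O[Si](C)(C)C(C)(C)C)OC(=O)N(C(C)C)C(C)C | intermediate
13 | (1S,14S)-14-[(tert-butyldimethylsilyl)oxy]-1-(2-lithio-3,5-dimethoxyphenyl)pentadecyl N,N-diisopropylcarbamate | COc1cc(OC)c([Li])c(c1)[C@H](CCCCCCCCCCCC[C@H](C)O[Si](C)(C)C(C)(C)C)OC(=O)N(C(C)C)C(C)C | intermediate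
14 | lithium alkoxide of 2-[(1S,14S)-14-[(tert-butyldimethylsilyl)oxy]-1-hydroxypentadecyl]-4,6-dimethoxy-N,N-diisopropylbenzamide | COc1cc(OC)c(C(=O)N(C(C)C)C(C)C)c(c1)[C@H](CCCCCCCCCCCC[C@H](C)O[Si](C)(C)C(C)(C)C)O[Li] | intermediate
15 | (3S)-3-[(13S)-13-hydroxytetradecyl]-5,7-dimethoxy-2-benzofuran-1(3H)-one | COc1cc(OC)c2c(c1)[C@H](CCCCCCCCCCCC[C@H](C)O)OC2=O | target

**Total step count:** 5
**Longest linear sequence:** 5 steps (1 → 3 → 7 → 11 → 12 → 15)

**Steps most likely to fail, with fallbacks**

Step 3 (lithiation/zincation/arylation: incomplete coupling, β-hydride elimination or eroded er). The fallback sets out from 7 and comes back at 11. Compound 7 is lithiated as before (s-BuLi/(+)-sparteine, Et2O, −78 °C) to 9. It is then trapped with commercial 2-(3,5-dimethoxyphenyl)-4,4,5,5-tetramethyl-1,3,2-dioxaborolane (COc1cc(OC)cc(c1)B1OC(C)(C)C(C)(C)O1) to give the lithium boronate complex F1. Warming with MgBr2·OEt2 in refluxing Et2O triggers a stereospecific 1,2-aryl shift with loss of the carbamate (lithiation–borylation, a 1,2-metallate rearrangement). This gives the secondary benzylic boronic ester F2. NaOH/H2O2 oxidises it with retention to the benzylic alcohol F3. O-Carbamoylation of F3 with 2 (NaH, THF, reflux) rejoins the route at 11. Boron replaces lithium with retention, the aryl group displaces the carbamate with inversion and the oxidation is retentive, so the same (+)-sparteine again gives (1S).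

Step 5 (carbamoyl shift or lactonisation of the hindered diisopropylamide stalls). The fallback sets out from 12 and comes back at 15. The carbamate of 12 is cleaved reductively (LiAlH4, THF, 0 → 50 °C) to the bromo alcohol F4. Pd-catalysed carbonylative lactonisation (Pd(OAc)2/dppf, CO 1 atm, K2CO3, toluene, 100 °C) closes the silyl-protected phthalide F5. Aqueous HCl/THF removes the TBS group to give 15.

Step 2 (Grignard formation beside the carbamate, or the in-flask silylation). The fallback sets out from 1 and comes back at 7. Compound 1 is deprotonated with MeMgBr (1 equiv, THF, 0 °C) and Mg is inserted to give the alkoxide-protected Grignard reagent F6. CuI-catalysed opening of 4 gives (S)-pentadecane-1,14-diol F7. Selective carbamoylation of the primary hydroxyl with 2 (Et3N, CH2Cl2, reflux; the hindered chloride discriminates against the secondary OH) gives the hydroxy carbamate F8. TBSCl/imidazole/DMF then gives 7.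

**Further compounds**
F1 | step 3 | lithium boronate complex of 9 with the arylboronic pinacol ester (C–B bond formed with retention) | [Li+].COc1cc(OC)cc(c1)[B-]2(OC(C)(C)C(C)(C)O2)[C@H](CCCCCCCCCCCC[C@H](C)O[Si](C)(C)C(C)(C)C)OC(=O)N(C(C)C)C(C)C
F2 | step 3 | 2-[(1S,14S)-14-[(tert-butyldimethylsilyl)oxy]-1-(3,5-dimethoxyphenyl)pentadecyl]-4,4,5,5-tetramethyl-1,3,2-dioxaborolane | COc1cc(OC)cc(c1)[C@H](CCCCCCCCCCCC[C@H](C)O[Si](C)(C)C(C)(C)C)B1OC(C)(C)C(C)(C)O1
F3 | step 3 | (1S,14S)-14-[(tert-butyldimethylsilyl)oxy]-1-(3,5-dimethoxyphenyl)pentadecan-1-ol | COc1cc(OC)cc(c1)[C@H](CCCCCCCCCCCC[C@H](C)O[Si](C)(C)C(C)(C)C)O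
F4 | step 5 | (1S,14S)-1-(2-bromo-3,5-dimethoxyphenyl)-14-[(tert-butyldimethylsilyl)oxy]pentadecan-1-ol | COc1cc(OC)c(Br)c(c1)[C@H](CCCCCCCCCCCC[C@H](C)O[Si](C)(C)C(C)(C)C)O
F5 | step 5 | (3S)-3-[(13S)-13-[(tert-butyldimethylsilyl)oxy]tetradecyl]-5,7-dimethoxy-2-benzofuran-1(3H)-one | COc1cc(OC)c2c(c1)[C@H](CCCCCCCCCCCC[C@H](C)O[Si](C)(C)C(C)(C)C)OC2=O
F6 | step 2 | bromomagnesium 12-(bromomagnesio)dodecan-1-olate | Br[Mg]OCCCCCCCCCCCC[Mg]Br
F7 | step 2 | (S)-pentadecane-1,14-diol | C[C@H](O)CCCCCCCCCCCCCO
F8 | step 2 | (S)-14-hydroxypentadecyl N,N-diisopropylcarbamate | C[C@H](O)CCCCCCCCCCCCCOC(=O)N(C(C)C)C(C)C
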